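**Plan**
1. Retrosynthetic cuts, from the end: the O–S bond of the sulfate; the aryl C–O bond between ring A and the C1 oxygen of ring B (SNAr on a 2-fluorobenzaldehyde whose formyl group later becomes the sulfated oxygen); the C1–O bond of ring B back to C1–B; and, as the key cut, the ring B bonds C1–C6 and C2–C3.
2. Enabling feature: ring B has Br on C3, C4, C5 and H on C6 in a row beside the oxygen-bearing C1 and C2. C3–C6 is therefore a 2,3,4-tribromothiophene 1,1-dioxide, and C1–C2 is an alkyne carrying boron on C1 and the ring C aryloxy group on C2.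
3. Forward: 2,4-dibromophenol (ring C) becomes the aryloxyalkynyl boronate (vinyl ether, bromination/dehydrobromination twice, borylation). Ring B is then built by [4+2] cycloaddition with loss of SO2, the boron is oxidised to the C1 phenol, ring A is attached by SNAr, and Baeyer–Villiger oxidation and sulfation finish.
4. Stereochemistry: the target has no stereocentre and no stereogenic double bond. The Z geometry of bromovinyl ether 9 is destroyed in step 5 and the bridgehead centres of adduct 14 are lost on extrusion.

Key step: step 7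

Assumption: the target is taken as the free hydrogen sulfate exactly as drawn; it is released by cation exchange in the last step and would be kept as its sodium salt if the free acid proves labile.

**Step 1**
Reactants: 1 tetrabromothiophene
Product: 3 2,3,4-tribromothiophene, via (3,4,5-tribromothiophen-2-yl)lithium 2 (not isolated)
Conditions: n-BuLi (1.0 equiv), THF, −78 °C; then MeOH, −78 °C → rt
Reagents that add atoms: none
Why: Bromine–lithium exchange with one equivalent of n-BuLi is selective for an alpha position of the perbrominated thiophene (the 2-thienyllithium is the more stable anion), and protonation of 2 leaves the 2,3,4-tribromo pattern.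

**Step 2**
Reactants: 3 2,3,4-tribromothiophene
Product: 4 2,3,4-tribromothiophene 1,1-dioxide
Conditions: urea·H2O2, (CF3CO)2O, CH2Cl2, 0 °C → rt; product kept cold
Reagents that add atoms: urea–hydrogen peroxide, NC(N)=O.OO (its oxygen is passed on by trifluoroperacetic acid, OOC(=O)C(F)(F)F, formed in the flask)
Why: Peracid S-oxidation of electron-poor halothiophenes with CF3CO3H runs through the sulfoxide to the 1,1-dioxide, and three bromines should make the resulting diene slow to dimerise, as for the tetrahalo analogues.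

**Step 3**
Reactants: 5 2,4-dibromophenol; 6 2,4,6-trivinylcyclotriboroxane–pyridine complex
Product: 7 2,4-dibromo-1-(vinyloxy)benzene
Conditions: Cu(OAc)2 (1 equiv), pyridine, CH2Cl2, rt, dry air
Reagents that add atoms: none
Why: Chan–Lam O-vinylation, the copper-mediated oxidative coupling of a phenol with a vinylboron reagent at room temperature, tolerates ortho-halophenols and leaves the aryl bromides untouched.

**Step 4**
Reactants: 7 2,4-dibromo-1-(vinyloxy)benzene
Product: 9 (Z)-2,4-dibromo-1-[(2-bromoethenyl)oxy]benzene, via 2,4-dibromo-1-(1,2-dibromoethoxy)benzene 8 (not isolated)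
Conditions: Br2 (1.0 equiv), CH2Cl2, −78 °C; then DBU, −78 °C → rt
Reagents that add atoms: bromine, BrBr
Why: Bromine adds to the electron-rich vinyl ether far faster than it substitutes the deactivated ring, and amidine-base dehydrobromination of the alpha,beta-dibromo ether is the classical entry to 2-bromovinyl ethers; the Z isomer is expected to predominate, and any E or 1-bromovinyl isomer converges on the same alkyne in step 5.

**Step 5**
Reactants: 9 (Z)-2,4-dibromo-1-[(2-bromoethenyl)oxy]benzene
Product: 10 2,4-dibromo-1-(ethynyloxy)benzene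
Conditions: KOtBu (2.2 equiv), THF, −78 → 0 °C; pH 7 buffer; used at once
Reagents that add atoms: none
Why: Anti-dehydrobromination (E2) of a Z-2-bromovinyl ether is the classical route to aryloxyacetylenes, and KOtBu at 0 °C neither metalates ring C nor attacks its bromines.

**Step 6**
Reactants: 10 2,4-dibromo-1-(ethynyloxy)benzene
Product: 13 2-[(2,4-dibromophenoxy)ethynyl]-4,4,5,5-tetramethyl-1,3,2-dioxaborolane, via lithium (2,4-dibromophenoxy)acetylide 11 (not isolated), via lithium alkynyl(isopropoxy)pinacolborate 12 (not isolated)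
Conditions: LiN(SiMe3)2 (1.05 equiv), THF, −78 °C; iPrOBpin, −78 °C; HCl (1.0 equiv, Et2O), −78 °C → rt; filtered under N2, used crude
Reagents that add atoms: 2-isopropoxy-4,4,5,5-tetramethyl-1,3,2-dioxaborolane, CC(C)OB1OC(C)(C)C(C)(C)O1
Why: Deprotonation of the terminal alkyne by the silylamide (too weak for ring metalation, unable to exchange bromine), trapping of the acetylide with the borate ester and release of the boronate from the ate complex with one equivalent of anhydrous HCl is the standard alkynylboronate synthesis.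

**Step 7**
Reactants: 4 2,3,4-tribromothiophene 1,1-dioxide; 13 2-[(2,4-dibromophenoxy)ethynyl]-4,4,5,5-tetramethyl-1,3,2-dioxaborolane
Product: 15 2-[3,4,5-tribromo-2-(2,4-dibromophenoxy)phenyl]-4,4,5,5-tetramethyl-1,3,2-dioxaborolane, via bridged sulfone cycloadduct 14 (not isolated)
Conditions: 13 (1.2 equiv), PhMe, 90 °C, slow N2 stream to sweep out SO2
Reagents that add atoms: none
Why: Proposed new method: the electron-poor diene of sulfone 4 and the push-pull alkyne 13 (aryloxy donor, boryl acceptor, highest electron density on the boron-bearing carbon) should combine in an inverse-electron-demand, asynchronous [4+2] cycloaddition to the bridged sulfone 14, which then loses SO2 by cheletropic extrusion with aromatisation as the driving force. The closest known reaction types are the benzannulations of tetrahalothiophene 1,1-dioxides with alkynes under loss of SO2 and the cycloaddition–extrusion benzannulations of alkynylboronates with 2-pyrones; a halothiophene dioxide has not been paired with an oxygen-substituted alkynylboronate. Ring B closes by intermolecular [4+2] cycloaddition that forms C1–C6 and C2–C3 in one operation, and expulsion of the sulfonyl bridge delivers it directly as a benzene carrying Br, Br, Br, H from 4 and aryloxy and boron from 13. No stereocentre remains, since the two bridgehead centres of racemic 14 vanish on extrusion. The step needs one orientation, the boron-bearing carbon bonding to the unsubstituted C5 of 4, and the polarisation of 13, the stabilisation of developing negative charge at the bromine- and sulfonyl-substituted C2 of the diene and the lower hindrance at the CH terminus all point that way. Chemoselectivity rests on the tribromo diene dimerising slowly and on the aryl ynol ether having no thermal retro-ene pathway at this temperature.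

**Step 8**
Reactants: 15 2-[3,4,5-tribromo-2-(2,4-dibromophenoxy)phenyl]-4,4,5,5-tetramethyl-1,3,2-dioxaborolane
Product: 16 3,4,5-tribromo-2-(2,4-dibromophenoxy)phenol
Conditions: NaBO3·4H2O (3 equiv), THF/H2O, rt
Reagents that add atoms: sodium perborate tetrahydrate, [Na+].[Na+].O[B-]1(O)OO[B-](O)(O)OO1 (hydrate water omitted)
Why: Perborate oxidation of an aryl C–B bond (peroxide addition to boron, 1,2-aryl shift to oxygen, hydrolysis) is mild enough for the aryl bromides and the diaryl ether.

**Step 9**
Reactants: 16 3,4,5-tribromo-2-(2,4-dibromophenoxy)phenol; 17 3,5-dibromo-2-fluorobenzaldehyde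
Product: 18 3,5-dibromo-2-[3,4,5-tribromo-2-(2,4-dibromophenoxy)phenoxy]benzaldehyde
Conditions: Cs2CO3 (1.5 equiv), DMF, 80 °C
Reagents that add atoms: none
Why: SNAr: the phenoxide of 16 displaces fluoride ortho to the formyl group through a Meisenheimer adduct, while the bromines of 17 sit meta to the formyl group and are not activated.

**Step 10**
Reactants: 18 3,5-dibromo-2-[3,4,5-tribromo-2-(2,4-dibromophenoxy)phenoxy]benzaldehyde
Product: 20 3,5-dibromo-2-[3,4,5-tribromo-2-(2,4-dibromophenoxy)phenoxy]phenol, via aryl formate 19 (not isolated)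
Conditions: mCPBA, CH2Cl2, 40 °C; then K2CO3, MeOH, rt
Reagents that add atoms: 3-chloroperbenzoic acid, OOC(=O)c1cccc(Cl)c1
Why: Baeyer–Villiger (Dakin-type) oxidation, in which the ortho-aryloxy group should let the aryl group migrate in the Criegee adduct to give formate 19, which methanolysis then cleaves.

**Step 11**
Reactants: 20 3,5-dibromo-2-[3,4,5-tribromo-2-(2,4-dibromophenoxy)phenoxy]phenol
Product: 22 bromoiesol A sulfate, via pyridinium aryl sulfate 21 (not isolated)
Conditions: SO3·pyridine (5 equiv), pyridine, 50 °C; then sulfonic acid resin (H+ form), MeOH/H2O, 0 °C; freeze-drying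
Reagents that add atoms: sulfur trioxide–pyridine complex, [O-]S(=O)(=O)[n+]1ccccc1
Why: O-Sulfation of the phenol with the sulfur trioxide–pyridine complex gives the pyridinium aryl sulfate, and cation exchange against the acid form of the resin frees the hydrogen sulfate.

**Compound list**
1 | tetrabromothiophene | Brc1sc(Br)c(Br)c1Br | starting material
2 | (3,4,5-tribromothiophen-2-yl)lithium | [Li]c1sc(Br)c(Br)c1Br | intermediate (not isolated)
3 | 2,3,4-tribromothiophene | Brc1scc(Br)c1Br | intermediate
4 | 2,3,4-tribromothiophene 1,1-dioxide | O=S1(=O)C=C(Br)C(Br)=C1Br | intermediate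
5 | 2,4-dibromophenol | Oc1ccc(Br)cc1Br | starting material
6 | 2,4,6-trivinylcyclotriboroxane–pyridine complex | C=CB1OB(C=C)OB(C=C)O1.c1ccncc1 | starting material
7 | 2,4-dibromo-1-(vinyloxy)benzene | C=COc1ccc(Br)cc1Br | intermediate
8 | 2,4-dibromo-1-(1,2-dibromoethoxy)benzene (racemic) | BrCC(Br)Oc1ccc(Br)cc1Br | intermediate (not isolated)
9 | (Z)-2,4-dibromo-1-[(2-bromoethenyl)oxy]benzene | Br/C=C\Oc1ccc(Br)cc1Br | intermediate
10 | 2,4-dibromo-1-(ethynyloxy)benzene | C#COc1ccc(Br)cc1Br | intermediate
11 | lithium (2,4-dibromophenoxy)acetylide | [Li]C#COc1ccc(Br)cc1Br | intermediate (not isolated)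
12 | lithium [(2,4-dibromophenoxy)ethynyl](isopropoxy)pinacolborate | [Li+].CC(C)O[B-]1(C#COc2ccc(Br)cc2Br)OC(C)(C)C(C)(C)O1 | intermediate (not isolated)
13 | 2-[(2,4-dibromophenoxy)ethynyl]-4,4,5,5-tetramethyl-1,3,2-dioxaborolane | CC1(C)OB(C#COc2ccc(Br)cc2Br)OC1(C)C | intermediate
14 | 1,5,6-tribromo-2-(2,4-dibromophenoxy)-3-(4,4,5,5-tetramethyl-1,3,2-dioxaborolan-2-yl)-7-thiabicyclo[2.2.1]hepta-2,5-diene 7,7-dioxide (racemic) | O=S1(=O)C2(Br)C(Br)=C(Br)C1C(B1OC(C)(C)C(C)(C)O1)=C2Oc1ccc(Br)cc1Br | intermediate (not isolated)
15 | 2-[3,4,5-tribromo-2-(2,4-dibromophenoxy)phenyl]-4,4,5,5-tetramethyl-1,3,2-dioxaborolane | CC1(C)OB(c2cc(Br)c(Br)c(Br)c2Oc2ccc(Br)cc2Br)OC1(C)C | intermediate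
16 | 3,4,5-tribromo-2-(2,4-dibromophenoxy)phenol | Oc1cc(Br)c(Br)c(Br)c1Oc1ccc(Br)cc1Br | intermediate
17 | 3,5-dibromo-2-fluorobenzaldehyde | O=Cc1cc(Br)cc(Br)c1F | starting material
18 | 3,5-dibromo-2-[3,4,5-tribromo-2-(2,4-dibromophenoxy)phenoxy]benzaldehyde | O=Cc1cc(Br)cc(Br)c1Oc1cc(Br)c(Br)c(Br)c1Oc1ccc(Br)cc1Br | intermediate
19 | 3,5-dibromo-2-[3,4,5-tribromo-2-(2,4-dibromophenoxy)phenoxy]phenyl formate | O=COc1cc(Br)cc(Br)c1Oc1cc(Br)c(Br)c(Br)c1Oc1ccc(Br)cc1Br | intermediate (not isolated)
20 | 3,5-dibromo-2-[3,4,5-tribromo-2-(2,4-dibromophenoxy)phenoxy]phenol | Oc1cc(Br)cc(Br)c1Oc1cc(Br)c(Br)c(Br)c1Oc1ccc(Br)cc1Br | intermediate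
21 | pyridinium 3,5-dibromo-2-[3,4,5-tribromo-2-(2,4-dibromophenoxy)phenoxy]phenyl sulfate | [O-]S(=O)(=O)Oc1cc(Br)cc(Br)c1Oc1cc(Br)c(Br)c(Br)c1Oc1ccc(Br)cc1Br.c1cc[nH+]cc1 | intermediate (not isolated)
22 | bromoiesol A sulfate, 3,5-dibromo-2-[3,4,5-tribromo-2-(2,4-dibromophenoxy)phenoxy]phenyl hydrogen sulfate | O=S(=O)(O)Oc1cc(Br)cc(Br)c1Oc1cc(Br)c(Br)c(Br)c1Oc1ccc(Br)cc1Br | target

**Step count**
Total: 11 steps. Longest linear sequence: 9 steps (5 → 22, steps 3–11); the diene branch (steps 1–2) joins at step 7.

**Steps most likely to fail**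

Step 7 (cycloaddition). The cycloaddition may stall, may take the opposite orientation, or may divert into stepwise [2+2] addition at the vinyl sulfone or into dimerisation of the diene before SO2 is lost. The fallback builds ring B from a preformed benzene by known reactions; it sets out from 2,4-dibromophenol 5 and rejoins the route at phenol 16. Commercial 4-bromo-2-fluorobenzaldehyde is brominated twice (NBS, conc. H2SO4, 60 °C; all directing effects converge on C5 and then C3) to 3,4,5-tribromo-2-fluorobenzaldehyde F1. SNAr with 5 (K2CO3, DMF, 60 °C) should give 3,4,5-tribromo-2-(2,4-dibromophenoxy)benzaldehyde F2. Baeyer–Villiger oxidation (mCPBA, CH2Cl2) to 3,4,5-tribromo-2-(2,4-dibromophenoxy)phenyl formate F3 and methanolysis (K2CO3, MeOH) should then deliver 16.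

Step 6 (borylation). The alkynyl C–B bond may be protonolysed, or the ynol ether hydrated, while HCl releases the boronate from ate complex 12. The fallback avoids acid altogether; it sets out from alkyne 10 and returns at boronate 13. The acetylide 11 (LiN(SiMe3)2, THF, −78 °C) is trapped with chlorobis(dimethylamino)borane, ClB(NMe2)2, to give [(2,4-dibromophenoxy)ethynyl]bis(dimethylamino)borane F4, and LiCl is filtered off. Alcoholysis of the aminoborane with pinacol (1 equiv, PhMe, rt, N2 stream) drives off dimethylamine and should leave 13 under neutral conditions.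

Step 10 (Baeyer–Villiger). Hydride rather than aryl migration in the Criegee adduct of the electron-poor aldehyde would lead to the benzoic acid instead of the formate. The fallback swaps the migrating competitor from hydrogen to methyl; it sets out from aldehyde 18 and returns at phenol 20. MeMgBr (THF, −78 °C) gives racemic 1-{3,5-dibromo-2-[3,4,5-tribromo-2-(2,4-dibromophenoxy)phenoxy]phenyl}ethanol F5. Dess–Martin periodinane gives 1-{3,5-dibromo-2-[3,4,5-tribromo-2-(2,4-dibromophenoxy)phenoxy]phenyl}ethanone F6. CF3CO3H (urea·H2O2, (CF3CO)2O, Na2HPO4, CH2Cl2), with aryl migrating in preference to methyl, gives 3,5-dibromo-2-[3,4,5-tribromo-2-(2,4-dibromophenoxy)phenoxy]phenyl acetate F7, and K2CO3 in MeOH gives 20.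

**Further compounds**
F1 | step 7 | 3,4,5-tribromo-2-fluorobenzaldehyde | O=Cc1cc(Br)c(Br)c(Br)c1F
F2 | step 7 | 3,4,5-tribromo-2-(2,4-dibromophenoxy)benzaldehyde | O=Cc1cc(Br)c(Br)c(Br)c1Oc1ccc(Br)cc1Br
F3 | step 7 | 3,4,5-tribromo-2-(2,4-dibromophenoxy)phenyl formate | O=COc1cc(Br)c(Br)c(Br)c1Oc1ccc(Br)cc1Br
F4 | step 6 | [(2,4-dibromophenoxy)ethynyl]bis(dimethylamino)borane | CN(C)B(C#COc1ccc(Br)cc1Br)N(C)C
F5 | step 10 | 1-{3,5-dibromo-2-[3,4,5-tribromo-2-(2,4-dibromophenoxy)phenoxy]phenyl}ethanol (racemic) | CC(O)c1cc(Br)cc(Br)c1Oc1cc(Br)c(Br)c(Br)c1Oc1ccc(Br)cc1Br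
F6 | step 10 | 1-{3,5-dibromo-2-[3,4,5-tribromo-2-(2,4-dibromophenoxy)phenoxy]phenyl}ethanone | CC(=O)c1cc(Br)cc(Br)c1Oc1cc(Br)c(Br)c(Br)c1Oc1ccc(Br)cc1Br
F7 | step 10 | 3,5-dibromo-2-[3,4,5-tribromo-2-(2,4-dibromophenoxy)phenoxy]phenyl acetate | CC(=O)Oc1cc(Br)cc(Br)c1Oc1cc(Br)c(Br)c(Br)c1Oc1ccc(Br)cc1Br
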